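## Structural features

The target is a 2,2-dimethylchroman: a dihydropyran (ring B: O1, C2, C3, C4, C4a, C8a) fused along C4a–C8a to a benzene ring (ring A) in which every position except C6 is substituted. Going round ring A, C4a carries the C4 methylene, C5 the E-styryl group, C6 a hydrogen, C7 the free phenol, C8 the prenyl group and C8a the ether oxygen O1. C7 and C8a therefore carry oxygen in a 1,3-relationship with the prenyl-bearing C8 between them. The only stereocentre is C3, a secondary carbinol of R configuration between the quaternary C2 and the benzylic C4; it has no stereogenic neighbour, so the task is absolute configuration, not relative configuration. Fragile groups are the phenol with its ortho prenyl group (acid closes a second chroman ring; oxidants attack the electron-rich ring and the trisubstituted alkene), the E-styryl double bond (no hydrogenation, no hydrogenolysis, no strong electrophiles) and the C3 hydroxyl next to the tertiary ether, which can end up in an isomeric five-membered ether if O3 is ever allowed to compete with O1. The real difficulty is placing five different groups on ring A in the right order while keeping the six-membered O1–C2 ether with a defined C3 carbinol. The key step uses the 1,3-dioxygen pattern C7/C8a: ring A is treated as the dehydrogenated form of a 2-prenylcyclohexane-1,3-dione whose C8a carbonyl is at the same time the carbonyl of a δ-lactone that already holds O1, C2, C3 and C4, so that C6, C7, C8 and the prenyl chain all come from one methyl ketone.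

## Logic of the disconnections

**17 to 16.** Only the O–Si bond at O3 is cut. The hydroxyl must stay masked through three amide-base steps and one acid step, and a silyl ether can leave with fluoride at a stage where acid is no longer tolerated. Nothing is gained in skeleton. The forward step must be non-acidic and non-oxidising.

**16 to 12 (through 13).** No skeletal bond is cut. The C5=C6 unsaturation and the aromatic tautomer are given up, so that ring A becomes a vinylogous ester with C7 as ketone and C8=C8a as enol ether. This exposes the 1,3-dicarbonyl relationship of C7 and C8a and turns the five-substituent arene problem into carbonyl chemistry. The forward steps must functionalise C6 alone and eliminate under conditions that two alkenes and the newly formed phenol survive.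

**12 to 8 and 9.** C5–C6 and C8–C8a are cut, and the enol ether O1–C8a is read as the C–O bond of a lactone. C8–C8a is an acylation bond between an enolate carbon and an ester carbonyl; C5–C6 is a conjugate-addition bond to the β-carbon of an unsaturated ester. One ketone supplies both nucleophilic carbons on either side of C7. The 30-carbon intermediate falls into a C22 lactone that keeps the stereocentre and a C8 ketone, and the positions of prenyl, styryl and both oxygens are fixed by connectivity alone. The forward step must make the enolate of 9 react first through its methyl carbon, add 1,4 and not at the styryl terminus, close only the six-membered ring, and return O1 (not O3) to C8a.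

**8 to 4 and 5 (through 6).** The exocyclic C4a=C5 double bond is cut as an aldol addition followed by loss of water. This is the standard route to an α-alkylidene lactone and lets the E-styryl unit arrive ready-made in 5. The forward dehydration must not cost the γ-silyloxy group; the geometry of the new double bond is not critical.

**4 to 3.** The ring oxygen O1 is taken out from between C8a and C2 (the reverse of an oxygen insertion). The oxygenated quaternary carbon becomes an ordinary α-quaternary carbon of a cyclopentanone. The forward oxidation must migrate the quaternary carbon and not the methylene, and O3 must already be protected so that the lactone cannot rearrange.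

**3 to 1 (through 2).** The O–Si bond and the C3–H bond are cut. The stereocentre is traced to the reduction of one of the two homotopic carbonyl groups of 1, an achiral C7 compound. The forward reduction needs a catalyst that tells the faces of these carbonyl groups apart and stops after one group.

## Other disconnections considered

**Alternative 1:** The cut is at C7–C8, C8a–C4a and C6–C7. Ring A is divided into the four carbons of 3-[(E)-2-phenylethenyl]cyclobut-2-en-1-one A3 (C4a, C5, C6, C7) and the two alkyne carbons of the chiral tert-alkyl alkynyl ether A2 (C8 with the prenyl group, C8a with the alkoxy group). In the forward step, heating A3 with A2 would start a sequence of four pericyclic events (ring opening, [2+2] addition to the alkyne, second ring opening, 6π closure) and a tautomerisation, ending in the resorcinol monoether A1.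

- In favour: ring A appears directly at the aromatic oxidation level, which is better than the chosen plan, where steps 7 and 8 are needed to reach the arene. The placement of hydroxyl, prenyl, ether oxygen and styryl follows from the mechanism, which equals the chosen plan. The stereocentre could come from the chiral pool, at least the equal of an enzymatic reduction.
- Against: A2 is an alkynyl ether of a tertiary alcohol with β-hydrogens. Such ethers are expected to fragment by retro-ene loss of an alkene at or below the temperature that A3 needs for ring opening. A1 also still lacks ring B: the C4–C4a bond would require acetal cleavage, activation of the primary carbon and an acid-mediated Friedel–Crafts closure on a ring carrying an ortho-prenyl phenol and a styryl group, with five- against six-membered closure as a further issue. A2 and A3 each need several steps.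
- Comparison: the chosen plan carries ring B and C3 through unchanged, whereas this alternative builds ring B last under the least tolerated conditions. Mechanistically it has fixed regiochemistry but a thermally fragile partner, against a polar annulation with two site selectivities. At least four steps follow its key step against three, and the fragments are longer to make.

**Alternative 2:** The cut is at O1–C2 and C3–C4 of ring B. Ring A is complete in the salicyl alcohol A5, and C2, C3 and the two methyl groups come from the isobutenylboronate A7. In the forward step a chiral phosphoric acid would dehydrate A5 to the ortho-quinone methide A6, which would add A7 in an inverse-demand hetero-Diels–Alder reaction, C3 bonding to C4 and O1 to the tertiary C2, to give the 3-borylchroman A4. Oxidation of the C–B bond with retention (NaBO3·4H2O) and desilylation would finish the synthesis.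

- In favour: ring B and the stereocentre are made in one catalytic step on a finished ring A, with no protecting group on O3. On convergence and on handling of O3 this alternative is better than the chosen plan. The two steps after its key step are equal to or fewer than the three of the chosen plan. The regiochemistry of the cycloaddition is well founded, because positive charge develops at the tertiary C2.
- Against: A7 is a weak nucleophile for an electron-poor heterodiene and offers the chiral acid no binding site, so rate and facial control are both doubtful. A6 has the styryl group next to its methylene carbon and could be trapped intramolecularly (cation–alkene closure to an indene). An ortho-prenyl phenol is exposed to Brønsted acid. The pentasubstituted A5 must itself be built by regioselective prenylation and hydroxymethylation, which is the very regiochemical problem that the chosen plan solves by construction.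
- Comparison: the alternative is shorter on paper from A5, but the length and the uncertainty are moved into the preparation of A5. The chosen plan sets C3 with a method of proven generality and keeps it as a spectator.

**Alternative 3:** The cut is at C4a–C5. The precursor A9 is read as the 2-alkylidenetetrahydropyran whose exocyclic carbon C8 carries the prenyl group and the C7 ketone, continuing through C6 to the cinnamoyl carbonyl C5. In the forward step mild acid would move the enol-ether double bond of A9 into ring B (C8a=C4a) with enolisation at C7; C4a would then add to C5 and loss of water would aromatise ring A. The product A8 is the 3-O-silyl ether of the target and is identical with 16.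

- In favour: ring B and C3 would come from the same lactone 4 as in the chosen plan (equal). The arene forms at the correct oxidation level without selenium (better). The endgame is the same single desilylation (equal).
- Against: A9 is a masked 1,3,5-tricarbonyl compound. Its C5 ketone sits in an enolised β-diketone and a cinnamoyl unit, so it is a weak carbon electrophile and also a conjugate acceptor. The enol oxygen at C5 can add to C8a and expel O1, which would open ring B and give a 4-pyranone, the classical competitor of carbocyclic aldol closure. C4a is only the γ-terminus of a vinylogous ester. Preparing A9 needs a regioselective C-acylation sequence of several steps.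
- Comparison: the chosen annulation has one productive cyclisation mode (the other enolate could only close a four-membered ring), whereas A9 has several. Step counts are expected to be similar.

Key step: step 6

**Remarks on the chemistry**

- Atom labels (C4a, C5, O1 and so on) are those of the chroman throughout; systematic names of the lactones use their own ring numbering.
- Assumption: a ketoreductase that reduces 1 to the R alcohol 2 can be picked from a commercial screening panel.
- The centre C3 keeps the descriptor R from 2 to 17, because the order oxygen > quaternary carbon > methylene > hydrogen holds there in every compound and no step touches it. The constitution, the E,E geometry and the R descriptor of 8, and the constitution of 12, were checked atom by atom against 17 and needed no change.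
- Design of 8, tightened at three points. (a) O3 is silylated at the stage of 2, before the ring oxygen is inserted, because a free 5-hydroxy lactone would rearrange to the five-membered lactone, and a free O3 would later compete with O1 for C8a. (b) The silyl group is tert-butyldimethylsilyl, robust enough for three amide-base steps and one mild acid step and still removable with fluoride. (c) The geometry of the exocyclic double bond of 8 is not a requirement, since C5 and C4a lose their configuration in step 8; only the E geometry of the styryl bond brought in with 5 must be kept.

## Route

**Step 1**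
Reactants: 1 2,2-dimethylcyclopentane-1,3-dione
Product: 2 (R)-3-hydroxy-2,2-dimethylcyclopentan-1-one
Conditions: ketoreductase (R-selective), NADP+ (cat.), iPrOH, phosphate buffer pH 7, 30 °C
Reagents that add atoms: none
Why: Enzymatic mono-reduction of a prochiral 2,2-disubstituted 1,3-dione (ketoreductase desymmetrisation); the two carbonyl groups are homotopic, so the enzyme's choice of face sets C3 as R, and the β-hydroxy ketone is a much poorer substrate than the dione, which should stop the reaction at 2.

**Step 2**
Reactants: 2 (R)-3-hydroxy-2,2-dimethylcyclopentan-1-one
Product: 3 (R)-3-(tert-butyldimethylsilyloxy)-2,2-dimethylcyclopentan-1-one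
Conditions: TBSCl, imidazole, DMF, rt
Reagents that add atoms: tert-butyldimethylsilyl chloride, CC(C)(C)[Si](C)(C)Cl
Why: Standard silylation of a secondary alcohol under nearly neutral conditions, mild enough that the β-hydroxy ketone should suffer neither retro-aldol cleavage nor elimination; the ether is put on before the oxidation so that the lactone of step 3 cannot rearrange.

**Step 3**
Reactants: 3 (R)-3-(tert-butyldimethylsilyloxy)-2,2-dimethylcyclopentan-1-one
Product: 4 (R)-5-(tert-butyldimethylsilyloxy)-6,6-dimethyltetrahydro-2H-pyran-2-one
Conditions: mCPBA, NaHCO3, CH2Cl2, 0 °C → rt
Reagents that add atoms: meta-chloroperoxybenzoic acid, OOC(=O)c1cccc(Cl)c1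
Why: Baeyer–Villiger oxidation; the quaternary α-carbon migrates in preference to the methylene, which places the ring oxygen (the later O1) on the gem-dimethyl carbon, and C3 takes no part and stays R.

**Step 4**
Reactants: 4 (R)-5-(tert-butyldimethylsilyloxy)-6,6-dimethyltetrahydro-2H-pyran-2-one; 5 (E)-cinnamaldehyde
Product: 6 (5R)-5-(tert-butyldimethylsilyloxy)-3-[(2E)-1-hydroxy-3-phenylprop-2-en-1-yl]-6,6-dimethyltetrahydro-2H-pyran-2-one (mixture of diastereomers at the two new centres)
Conditions: LiN(iPr)2, THF, −78 °C; 5, −78 °C; AcOH
Reagents that add atoms: none
Why: Aldol addition of a lactone lithium enolate to an enal, which at low temperature should take place at the carbonyl carbon; the silyloxy group is γ to the enolate carbon and cannot be eliminated, and the two new centres do not matter because both disappear in step 5.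

**Step 5**
Reactants: 6 (5R)-5-(tert-butyldimethylsilyloxy)-3-[(2E)-1-hydroxy-3-phenylprop-2-en-1-yl]-6,6-dimethyltetrahydro-2H-pyran-2-one
Product: 8 (3E,5R)-5-(tert-butyldimethylsilyloxy)-6,6-dimethyl-3-[(2E)-3-phenylprop-2-en-1-ylidene]tetrahydro-2H-pyran-2-one, via allylic mesylate 7 (not isolated)
Conditions: MsCl, Et3N, CH2Cl2, 0 °C; DBU, 0 °C → rt
Reagents that add atoms: none
Why: Sulfonylation followed by E1cB elimination through the lactone enolate; conjugation through to the phenyl ring drives the loss of methanesulfonate, the E alkylidene is the thermodynamically preferred isomer, and any allylic chloride formed from the labile mesylate should eliminate to the same diene under the same base.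

**Step 6**
Reactants: 8 (3E,5R)-5-(tert-butyldimethylsilyloxy)-6,6-dimethyl-3-[(2E)-3-phenylprop-2-en-1-ylidene]tetrahydro-2H-pyran-2-one; 9 6-methylhept-5-en-2-one
Product: 12 (3R)-3-(tert-butyldimethylsilyloxy)-2,2-dimethyl-8-(3-methylbut-2-en-1-yl)-5-[(E)-2-phenylethenyl]-2,3,4,4a,5,6-hexahydro-7H-chromen-7-one (mixture of C4a/C5 epimers), via keto lactone 10 (not isolated), via hydroxy dione 11 (not isolated)
Conditions: 9 (1.3 equiv) added to LiN(iPr)2 (1.4 equiv), THF, −78 °C; 8, −78 °C → rt; AcOH; PPTS (cat.), PhMe, 4 Å MS, 50 °C
Reagents that add atoms: none
Why: This is a Michael–Claisen [3+3] annulation of a ketone enolate with an α,β-unsaturated ester, here a lactone. The kinetic lithium enolate of 9 (ketone added to a slight excess of amide base at −78 °C, so that the methyl group is deprotonated and no free ketone remains to scramble it) adds through C6 to the β-carbon C5 of 8 and gives the lactone enolate of 10; proton transfer moves the charge to C8, and this enolate attacks the lactone carbonyl C8a in a 6-exo-trig acyl substitution that expels the tertiary alkoxide O1, closes the carbocycle and leaves the product as the stable enolate of the 2-prenyl-1,3-dione 11, so that one equivalent of base is enough. With a trace of PPTS the tertiary hydroxyl adds to C8a (6-exo-trig; C7 is out of reach) and water is lost, which closes ring B again as the vinylogous ester 12 without the O1–C2 bond or C3 ever being broken. The new centre C5 is set by the face of the conjugate addition and C4a by protonation (it can equilibrate through the dienol); neither is under useful control and neither needs to be, since both become sp2 in step 8. Attack at C5 and not at the styryl terminus or at the carbonyl carbon is expected from a hard lithium enolate under kinetic control toward a carbonyl shielded by its tertiary alkoxy group, and only the 1,4-adduct has a six-membered Claisen exit, so adducts formed reversibly elsewhere should drain back through it. The other enolate of 10 (at C6) could only close a four-membered ring, so the regiochemistry of the Claisen step is fixed by ring size. The silyl ether keeps O3 from competing with O1 for C8a, and the buffered acid should leave the prenyl group, the styryl group and the silyl ether untouched.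

**Step 7**
Reactants: 12 (3R)-3-(tert-butyldimethylsilyloxy)-2,2-dimethyl-8-(3-methylbut-2-en-1-yl)-5-[(E)-2-phenylethenyl]-2,3,4,4a,5,6-hexahydro-7H-chromen-7-one
Product: 13 (3R)-3-(tert-butyldimethylsilyloxy)-2,2-dimethyl-8-(3-methylbut-2-en-1-yl)-5-[(E)-2-phenylethenyl]-6-(phenylselanyl)-2,3,4,4a,5,6-hexahydro-7H-chromen-7-one (mixture of diastereomers)
Conditions: LiN(iPr)2, THF, −78 °C; PhSeCl, −78 °C; NH4Cl (aq)
Reagents that add atoms: benzeneselenenyl chloride, Cl[Se]c1ccccc1
Why: α-Selenenylation of a ketone enolate; kinetic deprotonation of a vinylogous ester takes place at the α′ position C6 and not at the γ position C4a, the electrophile should enter opposite the C5 styryl group (selenium cis to H5, as the later syn elimination requires), and at −78 °C the enolate should react with the selenenyl chloride far faster than the alkenes do.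

**Step 8**
Reactants: 13 (3R)-3-(tert-butyldimethylsilyloxy)-2,2-dimethyl-8-(3-methylbut-2-en-1-yl)-5-[(E)-2-phenylethenyl]-6-(phenylselanyl)-2,3,4,4a,5,6-hexahydro-7H-chromen-7-one
Product: 16 (3R)-3-(tert-butyldimethylsilyloxy)-2,2-dimethyl-8-(3-methylbut-2-en-1-yl)-5-[(E)-2-phenylethenyl]-3,4-dihydro-2H-chromen-7-ol, via selenoxide 14 (not isolated), via cross-conjugated dienone 15 (not isolated)
Conditions: mCPBA (1.0 equiv), CH2Cl2, −78 °C; iPr2NH, −78 °C → rt
Reagents that add atoms: none
Why: Selenoxide elimination used as a dehydrogenative aromatisation; one equivalent of peracid at −78 °C should oxidise selenium much faster than it epoxidises the prenyl or styryl alkene, the selenoxide eliminates syn towards H5 on warming to give dienone 15, and base-mediated loss of H4a tautomerises 15 to the phenol; the amine takes up the benzeneselenenic acid and can epimerise a cis selenoxide at C6.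

**Step 9**
Reactants: 16 (3R)-3-(tert-butyldimethylsilyloxy)-2,2-dimethyl-8-(3-methylbut-2-en-1-yl)-5-[(E)-2-phenylethenyl]-3,4-dihydro-2H-chromen-7-ol
Product: 17 (3R)-2,2-dimethyl-8-(3-methylbut-2-en-1-yl)-5-[(E)-2-phenylethenyl]-3,4-dihydro-2H-chromene-3,7-diol
Conditions: Bu4NF, AcOH, THF, rt → 40 °C
Reagents that add atoms: none
Why: Fluoride-induced cleavage of the Si–O bond; buffering with acetic acid avoids a free phenoxide, no acid strong enough to cyclise the ortho-prenyl phenol is present, and C3 is untouched, so 17 should be obtained as the R enantiomer.

## Compound list

1 | 2,2-dimethylcyclopentane-1,3-dione | CC1(C)C(=O)CCC1=O | starting material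
2 | (R)-3-hydroxy-2,2-dimethylcyclopentan-1-one | CC1(C)[C@H](O)CCC1=O | intermediate
3 | (R)-3-(tert-butyldimethylsilyloxy)-2,2-dimethylcyclopentan-1-one | CC1(C)[C@H](O[Si](C)(C)C(C)(C)C)CCC1=O | intermediate
4 | (R)-5-(tert-butyldimethylsilyloxy)-6,6-dimethyltetrahydro-2H-pyran-2-one | O=C1OC(C)(C)[C@H](O[Si](C)(C)C(C)(C)C)CC1 | intermediate
5 | (E)-cinnamaldehyde | O=C/C=C/c1ccccc1 | starting material
6 | (5R)-5-(tert-butyldimethylsilyloxy)-3-[(2E)-1-hydroxy-3-phenylprop-2-en-1-yl]-6,6-dimethyltetrahydro-2H-pyran-2-one (diastereomer mixture) | O=C1OC(C)(C)[C@H](O[Si](C)(C)C(C)(C)C)CC1C(O)/C=C/c1ccccc1 | intermediate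
7 | methanesulfonate of 6 (formed in the flask, not isolated) | O=C1OC(C)(C)[C@H](O[Si](C)(C)C(C)(C)C)CC1C(OS(C)(=O)=O)/C=C/c1ccccc1 | intermediate
8 | (3E,5R)-5-(tert-butyldimethylsilyloxy)-6,6-dimethyl-3-[(2E)-3-phenylprop-2-en-1-ylidene]tetrahydro-2H-pyran-2-one | O=C1OC(C)(C)[C@H](O[Si](C)(C)C(C)(C)C)C/C1=C\C=C\c1ccccc1 | intermediate
9 | 6-methylhept-5-en-2-one | CC(=O)CCC=C(C)C | starting material
10 | (5R)-5-(tert-butyldimethylsilyloxy)-6,6-dimethyl-3-[(1E)-9-methyl-5-oxo-1-phenyldeca-1,8-dien-3-yl]tetrahydro-2H-pyran-2-one (formed in the flask, not isolated) | O=C1OC(C)(C)[C@H](O[Si](C)(C)C(C)(C)C)CC1C(/C=C/c1ccccc1)CC(=O)CCC=C(C)C | intermediate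
11 | 4-[(2R)-2-(tert-butyldimethylsilyloxy)-3-hydroxy-3-methylbutyl]-2-(3-methylbut-2-en-1-yl)-5-[(E)-2-phenylethenyl]cyclohexane-1,3-dione (formed in the flask, not isolated) | CC(C)=CCC1C(=O)CC(/C=C/c2ccccc2)C(C[C@@H](O[Si](C)(C)C(C)(C)C)C(C)(C)O)C1=O | intermediate
12 | (3R)-3-(tert-butyldimethylsilyloxy)-2,2-dimethyl-8-(3-methylbut-2-en-1-yl)-5-[(E)-2-phenylethenyl]-2,3,4,4a,5,6-hexahydro-7H-chromen-7-one (C4a/C5 epimer mixture) | CC(C)=CCC1=C2OC(C)(C)[C@H](O[Si](C)(C)C(C)(C)C)CC2C(/C=C/c2ccccc2)CC1=O | intermediate
13 | 6-(phenylselanyl) derivative of 12 | CC(C)=CCC1=C2OC(C)(C)[C@H](O[Si](C)(C)C(C)(C)C)CC2C(/C=C/c2ccccc2)C([Se]c2ccccc2)C1=O | intermediate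
14 | selenoxide of 13 (formed in the flask, not isolated) | CC(C)=CCC1=C2OC(C)(C)[C@H](O[Si](C)(C)C(C)(C)C)CC2C(/C=C/c2ccccc2)C([Se](=O)c2ccccc2)C1=O | intermediate
15 | (3R)-3-(tert-butyldimethylsilyloxy)-2,2-dimethyl-8-(3-methylbut-2-en-1-yl)-5-[(E)-2-phenylethenyl]-2,3,4,4a-tetrahydro-7H-chromen-7-one (formed in the flask, not isolated) | CC(C)=CCC1=C2OC(C)(C)[C@H](O[Si](C)(C)C(C)(C)C)CC2C(/C=C/c2ccccc2)=CC1=O | intermediate
16 | (3R)-3-(tert-butyldimethylsilyloxy)-2,2-dimethyl-8-(3-methylbut-2-en-1-yl)-5-[(E)-2-phenylethenyl]-3,4-dihydro-2H-chromen-7-ol | CC(C)=CCc1c(O)cc(/C=C/c2ccccc2)c2c1OC(C)(C)[C@H](O[Si](C)(C)C(C)(C)C)C2 | intermediate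
17 | (3R)-2,2-dimethyl-8-(3-methylbut-2-en-1-yl)-5-[(E)-2-phenylethenyl]-3,4-dihydro-2H-chromene-3,7-diol | CC(C)=CCc1c(O)cc(/C=C/c2ccccc2)c2c1OC(C)(C)[C@H](O)C2 | target

## Step count and least certain steps

Total: 9 steps. Longest linear sequence: 9 steps (1 to 17); 5 and 9 are bought and enter in steps 4 and 6.

**Step 6 (key step).**
- Risk: proton transfer from the γ-methylene (C4) of 8 to the ketone enolate in place of C–C bond formation at the hindered, trisubstituted β-carbon, followed by loss of the silyloxy group from the extended enolate. If the conjugate addition needs warming, the methyl/methylene selectivity of the enolate can also erode, and addition at the styryl terminus or acylation at the lactone carbonyl can compete.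
- Fallback (polarity of the first bond reversed; sets out from 4, 5 and 9, returns at 10 and from there reaches 12): Claisen–Schmidt condensation of 9 with 5 (NaOH, EtOH/H2O), which for a methyl ketone takes place at the methyl group, would give (1E,3E)-9-methyl-1-phenyldeca-1,3,8-trien-5-one F1. The lithium enolate of 4 (LiN(iPr)2, THF, −78 °C) would then add to F1. Ester-type enolates are good donors towards enones, so the C4a–C5 bond would be made first, and the ketone enolate that results is that of 10. Warming should let the charge move to C8 and close on the lactone carbonyl to 11, and the acid treatment of step 6 then gives 12. The unreactive acceptor 8 is avoided (steps 4 and 5 drop out), while the Claisen closure and the reclosure of ring B stay as planned. Addition to the ketone carbonyl or to the styryl terminus must be held back by equilibration on warming, and those adducts again have no cyclisation exit.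

**Step 8.**
- Risk: return of the expelled benzeneselenenic acid to the electron-rich ring at C6 or to the prenyl double bond, epoxidation if any oxidant is left, and a selenoxide diastereomer that cannot reach the syn arrangement with H5.
- Fallback (sets out from 12, returns at 16, replaces steps 7 and 8): the lithium enolate of 12 (LiN(iPr)2, THF, −78 °C) is treated with N-tert-butylbenzenesulfinimidoyl chloride. The enolate is sulfenylated to the 6-(N-tert-butyl-S-phenylsulfinimidoyl) derivative of 12 F2, which should undergo intramolecular syn elimination below room temperature to 15 and tautomerise to 16. No oxidant and no selenium electrophile are present.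

**Step 7.**
- Risk: addition of the selenenyl chloride across the trisubstituted prenyl alkene, migration of the enolate to the γ-terminus so that the electrophile enters at C4a, and double selenenylation at C6.
- Fallback (sets out from 12, returns at 16): the enolate of 12 (two equivalents of LiN(iPr)2, since the product is more acidic) is sulfinylated with methyl benzenesulfinate, an ester electrophile that does not react with alkenes, to give the 6-(phenylsulfinyl) derivative of 12 F3. Thermolysis in toluene at 80–110 °C over CaCO3 with trimethyl phosphite as sulfenic acid trap should bring about the sulfoxide syn elimination to 15 and hence 16.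

**Step 5.**
- Risk: ionisation or chloride displacement of the doubly activated allylic sulfonate before elimination, incomplete control of the alkylidene geometry, and base-induced loss of the silyloxy group through γ-deprotonation once the dienyl lactone has formed.
- Fallback (sets out from 4, returns at 8, replaces steps 4 and 5): Horner–Wadsworth–Emmons olefination. The enolate of 4 is treated with diethyl chlorophosphate in the presence of a second equivalent of LiN(iPr)2, so that the enol phosphate formed first rearranges to diethyl [(5R)-5-(tert-butyldimethylsilyloxy)-6,6-dimethyl-2-oxotetrahydro-2H-pyran-3-yl]phosphonate F4. Olefination of 5 with F4 under mild conditions (LiCl, DBU, MeCN) gives 8 directly; an E/Z mixture at the new double bond would be acceptable.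

**Step 1.**
- Risk: insufficient discrimination between the two enantiotopic carbonyl faces by the enzyme chosen, preference for the S alcohol, or further reduction to the diol.
- Fallback (sets out from 1, returns at 2, no new compound): oxazaborolidine-catalysed borane reduction (CBS reduction) with BH3·SMe2 at low temperature. The catalyst enantiomer is chosen by the large/small model with the quaternary carbon as the large group, which points to the (S)-2-methyl-oxazaborolidine for the R alcohol.

## Further compounds

F1 | step 6 | (1E,3E)-9-methyl-1-phenyldeca-1,3,8-trien-5-one | CC(C)=CCCC(=O)/C=C/C=C/c1ccccc1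
F2 | step 8 | 6-(N-tert-butyl-S-phenylsulfinimidoyl) derivative of 12 | CC(C)=CCC1=C2OC(C)(C)[C@H](O[Si](C)(C)C(C)(C)C)CC2C(/C=C/c2ccccc2)C(S(=NC(C)(C)C)c2ccccc2)C1=O
F3 | step 7 | 6-(phenylsulfinyl) derivative of 12 | CC(C)=CCC1=C2OC(C)(C)[C@H](O[Si](C)(C)C(C)(C)C)CC2C(/C=C/c2ccccc2)C(S(=O)c2ccccc2)C1=O
F4 | step 5 | diethyl [(5R)-5-(tert-butyldimethylsilyloxy)-6,6-dimethyl-2-oxotetrahydro-2H-pyran-3-yl]phosphonate | O=C1OC(C)(C)[C@H](O[Si](C)(C)C(C)(C)C)CC1P(=O)(OCC)OCC
F0 | step 1 | none | none
A1 | alternative 1 | 3-{2-[(4R)-2,2-dimethyl-1,3-dioxolan-4-yl]propan-2-yloxy}-2-(3-methylbut-2-en-1-yl)-5-[(E)-2-phenylethenyl]phenol | CC(C)=CCc1c(O)cc(/C=C/c2ccccc2)cc1OC(C)(C)[C@H]1COC(C)(C)O1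
A2 | alternative 1 | (4R)-2,2-dimethyl-4-{2-[(5-methylhex-4-en-1-yn-1-yl)oxy]propan-2-yl}-1,3-dioxolane | CC(C)=CCC#COC(C)(C)[C@H]1COC(C)(C)O1
A3 | alternative 1 | 3-[(E)-2-phenylethenyl]cyclobut-2-en-1-one | O=C1C=C(/C=C/c2ccccc2)C1
A4 | alternative 2 | (3R)-2,2-dimethyl-8-(3-methylbut-2-en-1-yl)-5-[(E)-2-phenylethenyl]-3-(4,4,5,5-tetramethyl-1,3,2-dioxaborolan-2-yl)-7-(triisopropylsilyloxy)chroman | CC(C)=CCc1c(O[Si](C(C)C)(C(C)C)C(C)C)cc(/C=C/c2ccccc2)c2c1OC(C)(C)[C@H](B1OC(C)(C)C(C)(C)O1)C2
A5 | alternative 2 | 2-(hydroxymethyl)-6-(3-methylbut-2-en-1-yl)-3-[(E)-2-phenylethenyl]-5-(triisopropylsilyloxy)phenol | CC(C)=CCc1c(O)c(CO)c(/C=C/c2ccccc2)cc1O[Si](C(C)C)(C(C)C)C(C)C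
A6 | alternative 2 | 6-methylidene-2-(3-methylbut-2-en-1-yl)-5-[(E)-2-phenylethenyl]-3-(triisopropylsilyloxy)cyclohexa-2,4-dien-1-one | O=C1C(=C)C(/C=C/c2ccccc2)=CC(O[Si](C(C)C)(C(C)C)C(C)C)=C1CC=C(C)C
A7 | alternative 2 | 4,4,5,5-tetramethyl-2-(2-methylprop-1-en-1-yl)-1,3,2-dioxaborolane | CC(C)=CB1OC(C)(C)C(C)(C)O1
A8 | alternative 3 | (3R)-3-(tert-butyldimethylsilyloxy)-2,2-dimethyl-8-(3-methylbut-2-en-1-yl)-5-[(E)-2-phenylethenyl]-3,4-dihydro-2H-chromen-7-ol (identical with 16) | CC(C)=CCc1c(O)cc(/C=C/c2ccccc2)c2c1OC(C)(C)[C@H](O[Si](C)(C)C(C)(C)C)C2
A9 | alternative 3 | (1E)-6-[(5R)-5-(tert-butyldimethylsilyloxy)-6,6-dimethyloxan-2-ylidene]-9-methyl-1-phenyldeca-1,8-diene-3,5-dione | CC(C)=CCC(C(=O)CC(=O)/C=C/c1ccccc1)=C1OC(C)(C)[C@H](O[Si](C)(C)C(C)(C)C)CC1
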